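The amounts of target in these flasks lie between two ends: early, c(target) climbs on a straight line through the origin (the initial rate), and late it lies on a flat ceiling. The rule joins them at the crossing time, the ceiling divided by the early slope. A flask well short of that time reads slope times time, and one well past it reads the ceiling.

| flask | starting material | temperature | remark | time |
|---|---|---|---|---|
| zeta | 0.034 M | −20 °C | run made earlier |  |
| theta | 0.075 M | 8 °C | run made earlier |  |
| cedar | 0.050 M | 0 °C |  | 20 h |
| maple | 0.050 M | 15 °C |  | 20 h |
| larch | 0.050 M | 30 °C |  | 20 h |
| oak | 0.050 M | −15 °C |  | 20 h |

- zeta (time / h: target / %): 8.00: 0.9; 15.0: 2.2; 25.0: 4.8; 40.0: 6.1; 60.0: 10.1; 72.0: 9.8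
- theta (time / h: target / %): 3.00: 21.6; 6.00: 27.7; 10.0: 31.2; 15.0: 32.1; 20.0: 32.4; 25.0: 31.6

(readings scatter by 0.5 percentage points)

- the flask with the highest amount of target, in percent of the starting material charged ("all alike" if they lie within 1.5 percentage points) (cedar / maple / larch / oak / all alike)
- final target, as a percentage of the starting material charged, in cedar
- final target, as a percentage of the starting material charged, in maple
- final target, as a percentage of the starting material charged, in larch
- final target, as a percentage of the starting material charged, in oak



1. Time is given exactly. In this reckoning it scales the answer on the straight end and drops out on the flat end.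

2. The slope matters on the straight end. A scatter of 0.5 percentage points on the zeta reading at 25.0 h shifts the slope, and with it a straight-end answer, by 10.4%. It does not touch the ceiling.

3. The ceiling moves flat-end answers one for one, and it is the weak number: between the runs the temperature and the charge (0.034 M, 0.075 M) changed together.

4. Zeta gives a slope of 0.00192 h⁻¹ as a fraction of the charge, and theta 0.0720 h⁻¹, which is low, as that reading already stands at 66.7% of the highest theta reading. Taking the slope as exponential in temperature, with the difference in charge set aside, gives oak 0.00367 h⁻¹ and cedar 0.0256 h⁻¹.

5. With the theta reading of 32.4% taken as the ceiling, the crossing time of oak is 88.3 h. Oak stays on the straight end, since 20 h is shorter, and my reckoning gives 7.34%. Cedar crosses at 12.7 h, earlier than 20 h, so it bends, and the joined curve gives 25.7%. Reckoned with that same ceiling, larch crosses at 0.261 h, far short of 20 h, so its answer is a ceiling, and the runs give no reading of that ceiling at 30 °C.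

The forecast names larch and gives cedar 23%, maple 34%, larch 44% and oak 8%, with its ceiling rising with temperature: “The plateau therefore looks like an equilibrium or fixed limit, not exhaustion of starting material”. My cedar stands above its value.

The flasks give cedar 30.6%, maple 44.2%, larch 50.4% and oak 7.09%, and larch holds more than the others.

starting material → target (k = 0.0420 h⁻¹, Ea = 89.0 kJ mol⁻¹); starting material + target → side product B (k = 1.70 M⁻¹ h⁻¹, Ea = 67.0 kJ mol⁻¹); starting material → side product A (k = 0.00840 h⁻¹, Ea = 102 kJ mol⁻¹); (constants at 0 °C) At the same temperature the neighbour of larch with 0.20 M of starting material gives 26.1%. Oak, at 20 h against a crossing time of 88.3 h, still has 89.6% starting material. Cedar's crossing time of 12.7 h lies between 10.0 h and 20.0 h, over which target goes from 23.4% to 30.6%, and at 200 h cedar holds 35.2% target.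

The data were computed with made-up constants, and the scatter is random.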